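Atom labels (O1, C2, C3, C3a, C4–C7, C7a) are the benzofuran locants of the target and are used for the same atoms in every intermediate. Ring A is the carbocycle C3a–C4–C5–C6–C7–C7a and ring B is the dihydrofuran O1–C2–C3–C3a–C7a.

## Analysis of the target

Target 25 is a 3,5-dihydro-2H-1-benzofuran-6-one (C23H28O7). Ring B is a 2-aryl-3-methyl-dihydrofuran, and ring A is a six-membered carbocycle that cannot be aromatic because C5 is quaternary (allyl and methoxy). Its unsaturation is one linear dienone, O=C6–C7=C7a–C3a=C4, in which C7 and C7a each carry an enol-ether oxygen, so the C6 carbonyl is a doubly vinylogous ester. There are three stereocentres: C2 (S) and C3 (S) are adjacent and trans, and C5 (R) is separated from them by the sp2 atoms C3a and C4. Nothing can relay configuration from C2/C3 to C5, so C5 must be set on its own, and its two non-ring substituents (OMe and allyl) are of similar size. The 5-allyl-5-methoxy dienone can lose its quaternary centre under strong acid or heat (allyl migration or loss of methanol with aromatisation), the C2–O1 bond is benzylic, and the terminal alkene rules out hydrogenation, hydroboration and ozonolysis. The hard parts are the quaternary α-methoxy ketone carbon C5 in one absolute configuration, and the C3a=C4 double bond without passing through an arene. The strategy rests on ring B: O1, C2, C3, C3a and C7a have the connectivity and oxidation pattern of a γ-aryl butenolide (C7a the carboxyl carbon, C3a the α-carbon, C3 the β-carbon, C2 the γ-carbon). The rest of ring A, C4–C5–C6–C7, is a four-carbon chain oxygenated on every carbon (aldehyde C4, quaternary C5, ketone C6, methoxymethylene C7).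

## Retrosynthetic reasoning

**C3a=C4 alkene.** The double bond of 25 is traced back to a C4 oxygen in alcohol 23, removed through mesylate 24. C4 sits between C3a, which carries the only available hydrogen, and quaternary C5, so the elimination can give only the C3a=C4 isomer. It also erases the C3a and C4 configurations, so neither has to be controlled earlier.

**O1–C7a enol ether.** The vinylogous ester of 23 is opened to the cyclic 2-methoxy-1,3-diketone 22, whose benzylic C2 hydroxyl is three atoms from the C7a carbonyl. Only a five-membered hemiketal on C7a is possible, and its dehydration towards C7 gives the conjugated enol ether. The forward step needs only mild acid, which also frees the C4 hydroxyl from its silyl ether.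

**C7–C7a bond.** Diketone 22 is a δ-keto ester in disguise. Cutting C7–C7a gives lactone 21, in which the ketone's only enolisable carbon is the methoxymethylene C7 (C5 is quaternary) and the lactone carbonyl C7a is the acyl donor. Ring A then closes by an intramolecular Claisen condensation, and the lactone oxygen is released as the C2 alkoxide needed for the next step. The C4 hydroxyl is silylated first, because a free C4 alkoxide is β to both carbonyls and would undergo retro-aldol cleavage.

**C3a–C4 and C3–CH3 bonds (key disconnection).** The silyl ether 21 comes from aldol adduct 20. Cutting C3a–C4 and the C3–methyl bond in 20 leaves three components: butenolide 7, the methyl donor lithium dimethylcuprate 18, and keto aldehyde 17. Cutting here puts all 23 carbons and the three permanent stereocentres into one operation. The forward reaction must add methyl anti to the C2 aryl group, form the C3a–C4 bond at the aldehyde rather than the ketone of 17, and leave C5 untouched.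

**Butenolide 7.** The double bond of 7 is introduced last, without base, by selenoxide elimination from the saturated lactone 5 via selenide 6, because a γ-aryl butenolide racemises by γ-deprotonation. Lactone 5 comes from hydroxy ester 4, made by asymmetric transfer hydrogenation of aryl ketone 3, a reaction whose sense for aryl alkyl ketones is dependable. Ketone 3 is the enolate alkylation product of acetophenone 1 with bromoacetate 2. A propiolate alkynylation of the corresponding benzaldehyde would be equally short, but the reduction route has the more secure sense of induction.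

**Aldehyde 17.** Both carbonyls of 17 come from one double oxidation of diol 16, so C4 and C6 stay at the alcohol level until just before use. The C5–OMe bond of 16 is cut back to epoxy alcohol 15: acid-catalysed opening by the solvent alcohol at the tertiary epoxide carbon, with inversion, installs the methoxy group and leaves the epoxide oxygen on C6. Epoxide 15 comes from the Sharpless asymmetric epoxidation of allylic alcohol 14, which fixes C5 by a reaction of predictable sense and leaves the isolated allyl alkene alone. An esterase desymmetrisation of a prochiral malonate was not used, because its two groups at the prochiral carbon (OMe and allyl) are too alike for a predictable outcome. Alcohol 14 is the reduction product of enoate 13, made by an E-selective Wittig reaction of ylide 11 with methoxyacetaldehyde 12. Ylide 11 comes from C-allylation of ylide 8 with allyl bromide 9 via salt 10.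

## Alternatives that were turned down

**Alternative 1:** Cloke–Wilson ring expansion on a finished, saturated ring A. The O1–C2 bond is disconnected: the 3a,4-dihydro target A1 would come from the spiro-fused donor–acceptor cyclopropane A2, in which ring A already holds C5 and the cyclopropane is made of C3a, C3 and C2. In the forward step Sc(OTf)3 binds the dicarbonyl of A2, the C3a–C2 bond breaks towards the benzylic carbon, and the C7a enol oxygen closes on C2 to give ring B.
- In its favour: the key step forms a ring, there are few steps after it, and no sensitive β-keto aldehyde is handled. On these points it is stronger than the chosen route.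
- Against it: A1 lacks the C3a=C4 double bond. A late dehydrogenation of the vinylogous ester has no handle to direct it, and a leaving group placed at C3a could eliminate towards C3–H as well as C4–H, which would destroy the C3 stereocentre.
- The para methoxy group of the 3,4,5-trimethoxyphenyl donor is twisted out of conjugation by its two neighbours, so the donor is weaker than it looks and the opening needs forcing.
- The cyclopropane carbons of A2 would have to be set relative to a remote C5 whose two substituents offer almost no facial bias.
- In comparison, the chosen route carries a C4 oxygen out of the aldol, which fixes the position of the alkene, and it sets C5 independently by a reagent-controlled epoxidation.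

**Alternative 2:** Ring contraction of a flavene on an aromatic ring A. The C3–C3a bond is disconnected: the dihydrobenzofuran acetal A3 would come from the 2H-chromene A4. With PhI(OH)OTs (trivalent iodine) in methanol, the iodine adds to the chromene alkene, the aryl carbon migrates, and the pyran contracts to ring B with the expelled carbon as a dimethyl acetal.
- In its favour: the intermediates are robust arenes, and the contraction delivers the trans C2/C3 pair stereospecifically. On stability of intermediates it is stronger than the chosen route.
- Against it: from A3 the acetal must be taken down to a methyl group over several steps, the allyl group must be brought to C5 by O-allylation and Claisen rearrangement, and C5 is created last by oxidative dearomatisation in methanol.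
- That last step is the flaw. Methanol attacks a 2-methoxyphenol preferentially at the methoxy-bearing carbon C7 (giving the quinone monoketal) or para, not at the allyl-bearing C5. Even at C5 there is no facial control from the distant C2/C3 centres, and such ortho-quinol ethers dimerise readily.
- In comparison, the chosen strategy brings C5 in enantiopure and never has to differentiate the faces of a planar ring.

**Alternative 3:** Carbene-catalysed crossed benzoin closing ring A at C5–C6. The α-ketol A5 would come from the keto aldehyde A6, in which ring B is complete. A chiral triazolium-derived carbene turns the C6 aldehyde into an acyl anion equivalent that adds to the C5 ketone, closing ring A and creating the tertiary carbinol.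
- In its favour: ring A and a tetrasubstituted C5 are made catalytically in one step, and intramolecular aldehyde–ketone benzoin reactions are well established for six-membered rings. In atom economy and in access to either C5 epimer by choice of catalyst it is stronger than the chosen route.
- Against it: the aldehyde of A6 is a β-alkoxy enal whose β-carbon (C7a) carries O1 as a leaving group. Carbenes divert such substrates into homoenolate and redox pathways, which would open ring B.
- The allyl ketone of A6 is enolisable on both sides and conjugates easily under the basic conditions.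
- A5 still needs O-methylation of a hindered tertiary α-ketol, which is open to retro-benzoin cleavage and ketol rearrangement, and it still lacks the C3a=C4 double bond.
- In comparison, the chosen route installs the C5 methoxy group on a simple acyclic diol before coupling and obtains the alkene by elimination.

Key step: step 10

## Remarks on the chemistry

- Methoxyacetaldehyde 12 is taken as the commercial reagent, distilled before use.
- Compound 22 is written as its diketo form; it should exist as a mixture of enol and hemiketal tautomers, all of which converge in step 13.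
- Compounds 20–24 are mixtures of the two C4 epimers, and 6 is a mixture of C3 epimers; these centres are removed later.

## Route

Step 1
Reactants: 1 3',4',5'-trimethoxyacetophenone; 2 methyl bromoacetate
Product: 3 methyl 4-oxo-4-(3,4,5-trimethoxyphenyl)butanoate
Conditions: LiHMDS, THF, −78 °C; then 2, −78 → 0 °C
Reagents that add atoms: none
Why: Alkylation of a kinetic aryl methyl ketone enolate with an α-halo ester; the ketone has one enolisable position and bromoacetate is a reactive SN2 partner.

Step 2
Reactants: 3 methyl 4-oxo-4-(3,4,5-trimethoxyphenyl)butanoate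
Product: 5 (5S)-5-(3,4,5-trimethoxyphenyl)oxolan-2-one, via (S)-hydroxy ester 4 (not isolated)
Conditions: RuCl(p-cymene)[(S,S)-TsDPEN] (1 mol%), HCO2H–Et3N (5:2), 40 °C; then TsOH·H2O (cat.), toluene, 60 °C
Reagents that add atoms: none
Why: Noyori asymmetric transfer hydrogenation of an aryl alkyl ketone; the (S,S)-ligand should deliver hydride to give the (S)-benzylic alcohol as it does for acetophenone, and the γ-hydroxy ester then closes to the γ-lactone with loss of methanol.

Step 3
Reactants: 5 (5S)-5-(3,4,5-trimethoxyphenyl)oxolan-2-one
Product: 7 (5S)-5-(3,4,5-trimethoxyphenyl)furan-2(5H)-one, via 3-phenylselanyl lactone 6 (not isolated)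
Conditions: LDA, THF, −78 °C; PhSeBr; then 30% H2O2, CH2Cl2, 0 °C → rt
Reagents that add atoms: none
Why: α-Selenenylation of the lactone enolate followed by selenoxide syn-elimination; the only β-hydrogens are on C3 of the butenolide-to-be, so only the endocyclic alkene can form. C2 is not touched, because LDA removes only the α-proton of the saturated lactone and the elimination runs without base.

Step 4
Reactants: 8 ethyl (triphenylphosphoranylidene)acetate; 9 allyl bromide
Product: 11 ethyl 2-(triphenylphosphoranylidene)pent-4-enoate, via allylated phosphonium bromide 10 (not isolated)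
Conditions: EtOAc, reflux; then 2 M NaOH, CH2Cl2, 0 °C
Reagents that add atoms: none
Why: C-Alkylation of a stabilised ylide with an allylic halide, then deprotonation of the phosphonium salt to restore the ylide.

Step 5
Reactants: 11 ethyl 2-(triphenylphosphoranylidene)pent-4-enoate; 12 methoxyacetaldehyde
Product: 13 ethyl (2E)-4-methoxy-2-(prop-2-en-1-yl)but-2-enoate
Conditions: CH2Cl2, rt → 40 °C
Reagents that add atoms: none
Why: Wittig olefination with an α-substituted stabilised ylide, which should place the ester trans to the new CH2OMe substituent (E).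

Step 6
Reactants: 13 ethyl (2E)-4-methoxy-2-(prop-2-en-1-yl)but-2-enoate
Product: 14 (2E)-4-methoxy-2-(prop-2-en-1-yl)but-2-en-1-ol
Conditions: DIBAL-H (2.2 equiv), CH2Cl2, −78 → 0 °C; Rochelle salt
Reagents that add atoms: none
Why: 1,2-Reduction of an α,β-unsaturated ester to the allylic alcohol; neither alkene is affected.

Step 7
Reactants: 14 (2E)-4-methoxy-2-(prop-2-en-1-yl)but-2-en-1-ol
Product: 15 [(2S,3S)-3-(methoxymethyl)-2-(prop-2-en-1-yl)oxiran-2-yl]methanol
Conditions: Ti(OiPr)4 (10 mol%), L-(+)-diethyl tartrate (12 mol%), t-BuOOH, 4 Å MS, CH2Cl2, −20 °C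
Reagents that add atoms: tert-butyl hydroperoxide CC(C)(C)OO
Why: Sharpless asymmetric epoxidation; with the L-(+)-tartrate, (E)-2,3-disubstituted allylic alcohols should give the (2S,3S)-epoxide, which fixes C5. The hydroxyl-directed titanium peroxide ignores the isolated allyl alkene.

Step 8
Reactants: 15 [(2S,3S)-3-(methoxymethyl)-2-(prop-2-en-1-yl)oxiran-2-yl]methanol
Product: 16 (2R,3S)-2,4-dimethoxy-2-(prop-2-en-1-yl)butane-1,3-diol
Conditions: CSA (10 mol%), MeOH, −20 → 0 °C
Reagents that add atoms: methanol CO
Why: Acid-catalysed epoxide alcoholysis; the protonated epoxide should be attacked at the tertiary carbon C5 (the other epoxide carbon is secondary and deactivated by its CH2OMe group) from the rear, so C5 is inverted to the (R) methyl ether and the epoxide oxygen stays on C6.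

Step 9
Reactants: 16 (2R,3S)-2,4-dimethoxy-2-(prop-2-en-1-yl)butane-1,3-diol
Product: 17 (2R)-2-methoxy-2-(2-methoxyacetyl)pent-4-enal
Conditions: Dess–Martin periodinane (3 equiv), CH2Cl2, 0 °C → rt; used at once
Reagents that add atoms: none
Why: Dess–Martin oxidation of the primary and the secondary alcohol in one operation; the non-basic conditions avoid retro-aldol cleavage of the half-oxidised intermediates, and C5 has no hydrogen to epimerise.

Step 10
Reactants: 7 (5S)-5-(3,4,5-trimethoxyphenyl)furan-2(5H)-one; 17 (2R)-2-methoxy-2-(2-methoxyacetyl)pent-4-enal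
Product: 20 (3R,4S,5S)-3-[(2R)-1-hydroxy-2-methoxy-2-(methoxyacetyl)pent-4-en-1-yl]-4-methyl-5-(3,4,5-trimethoxyphenyl)oxolan-2-one (both C4 carbinol epimers), via lithium dimethylcuprate 18 (not isolated), via silyl ketene acetal 19 (not isolated)
Conditions: CuI, MeLi (2 equiv), Et2O, 0 °C; 7, Me3SiCl, THF, −78 °C; Et3N, pentane, filtration under Ar, evaporation; 17, BF3·OEt2, CH2Cl2, −78 °C; 1 M HCl–THF, 0 °C
Reagents that add atoms: methyllithium C[Li]
Why: The cuprate 18 (monovalent copper) should add its methyl group to C3 of 7 on the face anti to the C2 aryl group, and the resulting lactone enolate is silylated on oxygen by Me3SiCl present in the flask to give the cyclic silyl ketene acetal 19. After copper and lithium salts are filtered off, BF3·OEt2 activates the formyl group of 17 and C3a of 19 adds to it through an open Mukaiyama transition state on the face anti to the new C3 methyl group; the silyl group passes to the aldolate oxygen and is removed on acidic work-up. The closest known reaction type is the tandem cuprate conjugate addition, enolate trapping and aldol addition (three-component coupling) on butenolides and cyclopentenones, which gives trans,trans products. No ring is closed; the C3–CH3 and C3a–C4 bonds are formed. C3 is controlled by the C2 aryl group (substrate control), C3a by the C3 methyl group, and C4 is not controlled; C3a and C4 are erased in steps 13 and 14. The step needs 1,4-addition rather than γ-deprotonation of 7, which the soft cuprate with Me3SiCl at −78 °C should secure. It also needs reaction at the aldehyde rather than the ketone of 17, which follows from the higher electrophilicity and Lewis basicity of the formyl group. C5 is safe because it has no hydrogen and because the Lewis-acidic, non-nucleophilic conditions avoid deformylation of the β-keto aldehyde.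

Step 11
Reactants: 20 aldol adduct
Product: 21 (3R,4S,5S)-3-[(2R)-2-methoxy-2-(methoxyacetyl)-1-(triethylsilyloxy)pent-4-en-1-yl]-4-methyl-5-(3,4,5-trimethoxyphenyl)oxolan-2-one
Conditions: Et3SiOTf, 2,6-lutidine, CH2Cl2, −78 → 0 °C
Reagents that add atoms: triethylsilyl trifluoromethanesulfonate CC[Si](CC)(CC)OS(=O)(=O)C(F)(F)F
Why: Silylation of a hindered secondary alcohol with a silyl triflate; the silyl ether blocks retro-aldol cleavage at C4 during the basic ring closure.

Step 12
Reactants: 21 silyl ether
Product: 22 (4R,6R)-6-[(1S,2S)-1-hydroxy-1-(3,4,5-trimethoxyphenyl)propan-2-yl]-2,4-dimethoxy-4-(prop-2-en-1-yl)-5-(triethylsilyloxy)cyclohexane-1,3-dione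
Conditions: LiHMDS (2.5 equiv), THF, −78 → 0 °C; AcOH
Reagents that add atoms: none
Why: Intramolecular Claisen (Dieckmann-type) condensation of a δ-keto ester: LiHMDS should remove the more acidic ketone α-proton at C7 (the only one, since C5 is quaternary) rather than the lactone α-proton, and the enolate acylates on the lactone carbonyl C7a to close ring A. Collapse of the adduct releases the C2 alkoxide and gives the stabilised diketonate, which drives the reaction and protects C3a–H from deprotonation.

Step 13
Reactants: 22 hydroxy diketone
Product: 23 (2S,3S,3aR,5R)-4-hydroxy-5,7-dimethoxy-3-methyl-5-(prop-2-en-1-yl)-2-(3,4,5-trimethoxyphenyl)-3,3a,4,5-tetrahydro-1-benzofuran-6(2H)-one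
Conditions: TsOH·H2O (0.2 equiv), CH2Cl2–MeOH (5:1), rt; then toluene, 4 Å MS, 40 °C
Reagents that add atoms: none
Why: Acid-catalysed hemiketalisation of the C2 hydroxyl on the C7a carbonyl (five-membered ring, the only one possible) and dehydration towards C7 give the conjugated vinylogous ester, and the triethylsilyl ether is solvolysed under the same conditions. The benzylic C2–O bond should hold, since the twisted para methoxy group makes the aryl ring a poor cation stabiliser.

Step 14
Reactants: 23 hydroxy vinylogous ester
Product: 25 (2S,3S,5R)-5,7-dimethoxy-3-methyl-5-(prop-2-en-1-yl)-2-(3,4,5-trimethoxyphenyl)-3,5-dihydro-1-benzofuran-6(2H)-one, via C4 mesylate 24 (not isolated)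
Conditions: MsCl, Et3N, CH2Cl2, 0 °C; then DBU, rt → 40 °C
Reagents that add atoms: none
Why: Mesylation and base-induced elimination (E1cB through the vinylogous enolate at C3a); C3a–H is the only hydrogen next to C4, so only the C3a=C4 alkene can form, and both C4 epimers converge on 25. C2, C3 and C5 carry no acidic hydrogen under these conditions.

## Compound list

1 | 3',4',5'-trimethoxyacetophenone | CC(=O)c1cc(OC)c(OC)c(OC)c1 | starting material
2 | methyl bromoacetate | COC(=O)CBr | starting material
3 | methyl 4-oxo-4-(3,4,5-trimethoxyphenyl)butanoate | COC(=O)CCC(=O)c1cc(OC)c(OC)c(OC)c1 | intermediate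
4 | methyl (4S)-4-hydroxy-4-(3,4,5-trimethoxyphenyl)butanoate | COC(=O)CC[C@H](O)c1cc(OC)c(OC)c(OC)c1 | intermediate
5 | (5S)-5-(3,4,5-trimethoxyphenyl)oxolan-2-one | O=C1CC[C@@H](c2cc(OC)c(OC)c(OC)c2)O1 | intermediate
6 | (5S)-3-(phenylselanyl)-5-(3,4,5-trimethoxyphenyl)oxolan-2-one (C3 epimers) | O=C1C([Se]c2ccccc2)C[C@@H](c2cc(OC)c(OC)c(OC)c2)O1 | intermediate
7 | (5S)-5-(3,4,5-trimethoxyphenyl)furan-2(5H)-one | O=C1C=C[C@@H](c2cc(OC)c(OC)c(OC)c2)O1 | intermediate
8 | ethyl (triphenylphosphoranylidene)acetate | CCOC(=O)C=P(c1ccccc1)(c1ccccc1)c1ccccc1 | starting material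
9 | allyl bromide | C=CCBr | starting material
10 | (1-ethoxy-1-oxopent-4-en-2-yl)triphenylphosphonium bromide | CCOC(=O)C(CC=C)[P+](c1ccccc1)(c1ccccc1)c1ccccc1.[Br-] | intermediate
11 | ethyl 2-(triphenylphosphoranylidene)pent-4-enoate | CCOC(=O)C(CC=C)=P(c1ccccc1)(c1ccccc1)c1ccccc1 | intermediate
12 | methoxyacetaldehyde | COCC=O | starting material
13 | ethyl (2E)-4-methoxy-2-(prop-2-en-1-yl)but-2-enoate | CCOC(=O)/C(CC=C)=C/COC | intermediate
14 | (2E)-4-methoxy-2-(prop-2-en-1-yl)but-2-en-1-ol | C=CC/C(CO)=C\COC | intermediate
15 | [(2S,3S)-3-(methoxymethyl)-2-(prop-2-en-1-yl)oxiran-2-yl]methanol | C=CC[C@@]1(CO)O[C@H]1COC | intermediate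
16 | (2R,3S)-2,4-dimethoxy-2-(prop-2-en-1-yl)butane-1,3-diol | C=CC[C@@]([C@@H](O)COC)(OC)CO | intermediate
17 | (2R)-2-methoxy-2-(2-methoxyacetyl)pent-4-enal | C=CC[C@@](C(=O)COC)(OC)C=O | intermediate
18 | lithium dimethylcuprate | [Li+].C[Cu-]C | intermediate
19 | trimethyl{[(4S,5S)-4-methyl-5-(3,4,5-trimethoxyphenyl)-4,5-dihydrofuran-2-yl]oxy}silane | C[Si](C)(C)OC1=C[C@H](C)[C@@H](c2cc(OC)c(OC)c(OC)c2)O1 | intermediate
20 | (3R,4S,5S)-3-[(2R)-1-hydroxy-2-methoxy-2-(methoxyacetyl)pent-4-en-1-yl]-4-methyl-5-(3,4,5-trimethoxyphenyl)oxolan-2-one (C4 carbinol epimers) | C=CC[C@@](C(=O)COC)(OC)C(O)[C@@H]1C(=O)O[C@H](c2cc(OC)c(OC)c(OC)c2)[C@H]1C | intermediate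
21 | (3R,4S,5S)-3-[(2R)-2-methoxy-2-(methoxyacetyl)-1-(triethylsilyloxy)pent-4-en-1-yl]-4-methyl-5-(3,4,5-trimethoxyphenyl)oxolan-2-one | C=CC[C@@](C(=O)COC)(OC)C(O[Si](CC)(CC)CC)[C@@H]1C(=O)O[C@H](c2cc(OC)c(OC)c(OC)c2)[C@H]1C | intermediate
22 | (4R,6R)-6-[(1S,2S)-1-hydroxy-1-(3,4,5-trimethoxyphenyl)propan-2-yl]-2,4-dimethoxy-4-(prop-2-en-1-yl)-5-(triethylsilyloxy)cyclohexane-1,3-dione | C=CC[C@@]1(OC)C(O[Si](CC)(CC)CC)[C@@H]([C@H](C)[C@H](O)c2cc(OC)c(OC)c(OC)c2)C(=O)C(OC)C1=O | intermediate
23 | (2S,3S,3aR,5R)-4-hydroxy-5,7-dimethoxy-3-methyl-5-(prop-2-en-1-yl)-2-(3,4,5-trimethoxyphenyl)-3,3a,4,5-tetrahydro-1-benzofuran-6(2H)-one | C=CC[C@@]1(OC)C(O)[C@@H]2C(=C(OC)C1=O)O[C@H](c1cc(OC)c(OC)c(OC)c1)[C@H]2C | intermediate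
24 | C4 methanesulfonate of 23 | C=CC[C@@]1(OC)C(OS(C)(=O)=O)[C@@H]2C(=C(OC)C1=O)O[C@H](c1cc(OC)c(OC)c(OC)c1)[C@H]2C | intermediate
25 | (2S,3S,5R)-5,7-dimethoxy-3-methyl-5-(prop-2-en-1-yl)-2-(3,4,5-trimethoxyphenyl)-3,5-dihydro-1-benzofuran-6(2H)-one | C=CC[C@@]1(OC)C=C2C(=C(OC)C1=O)O[C@H](c1cc(OC)c(OC)c(OC)c1)[C@H]2C | target

## Step count and least certain steps

Total: 14 steps. Longest linear sequence: 11 steps (steps 4–14, from 8 and 9); the butenolide branch (steps 1–3) joins at step 10.

**Step 10 (key step).** The silyl ketene acetal 19 is trisubstituted and flanked by the C3 methyl group, and the aldehyde of 17 is neopentylic, so the carbon–carbon bond formation may be slow. Adventitious acid could then protodesilylate 19, or the ketone could begin to compete. A second risk is γ-deprotonation of 7 by the cuprate, which would erode the C2 configuration.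
Fallback: from 7 the conjugate addition is run on its own and quenched with aqueous NH4Cl to give the isolated trans-lactone (4S,5S)-4-methyl-5-(3,4,5-trimethoxyphenyl)oxolan-2-one F1. Its lithium enolate (LDA, THF, −78 °C) is transmetalated with ClTi(OiPr)3 and added to 17 in a closed, metal-centred aldol addition; titanium enolates of this kind discriminate strongly for aldehydes over ketones. Buffered work-up returns to the route at 20.

**Step 8.** The opening may lose regioselectivity (attack at C6) or, if the protonated epoxide ionises fully, lose stereospecificity at C5 or suffer a hydride shift. Both epoxide carbons carry an inductively withdrawing oxygenated substituent, so the preference for the tertiary carbon rests on substitution alone.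
Fallback: from 15 the primary alcohol is converted into the tert-butyl carbonate tert-butyl {[(2S,3S)-3-(methoxymethyl)-2-(prop-2-en-1-yl)oxiran-2-yl]methyl} carbonate F2 (Boc2O, DMAP). BF3·OEt2 then makes the carbonate carbonyl oxygen open the epoxide intramolecularly at C5, five-membered and necessarily with inversion, giving the cyclic carbonate (4R)-4-[(1S)-1-hydroxy-2-methoxyethyl]-4-(prop-2-en-1-yl)-1,3-dioxolan-2-one F3. Aqueous NaOH gives the triol (2R,3S)-4-methoxy-2-(prop-2-en-1-yl)butane-1,2,3-triol F4. Benzaldehyde dimethyl acetal with CSA ties the primary and secondary hydroxyls into the six-membered acetal (4S,5R)-4-(methoxymethyl)-2-phenyl-5-(prop-2-en-1-yl)-1,3-dioxan-5-ol F5. NaH and MeI methylate the remaining tertiary hydroxyl to give (4S,5R)-5-methoxy-4-(methoxymethyl)-2-phenyl-5-(prop-2-en-1-yl)-1,3-dioxane F6, and aqueous acetic acid removes the acetal, returning to the route at 16.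

**Step 12.** Deprotonation may occur at the lactone α-carbon C3a instead of C7. The lactone enolate would expel the C4 silanolate to give an alkylidene lactone that cannot close ring A. O-acylation of the ketone enolate is a second, reversible diversion.
Fallback: from 21 the lactone is opened with the aluminium amide from Me3Al and MeNH(OMe)·HCl to give the hydroxy Weinreb amide (2R,3S,4S)-4-hydroxy-N-methoxy-2-[(2R)-2-methoxy-2-(methoxyacetyl)-1-(triethylsilyloxy)pent-4-en-1-yl]-N,3-dimethyl-4-(3,4,5-trimethoxyphenyl)butanamide F7. The C2 hydroxyl is silylated (Et3SiOTf, 2,6-lutidine) to give the bis(triethylsilyl) ether of that amide F8. LiHMDS then closes ring A by acylation of the C7 enolate on the Weinreb amide, whose α-proton is less acidic than that of the lactone, giving the C2,C4-bis(triethylsilyl) ether of the cyclic diketone F9. The acid treatment of step 13 removes both silyl groups and closes ring B, returning to the route at 23.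

**Step 14.** The C4 epimer whose mesylate is syn to C3a–H cannot eliminate in an anti-periplanar way and must go through the fully formed vinylogous enolate, which DBU may generate too slowly. Heating to force it risks the quaternary dienone.
Fallback: from 23 both epimers are oxidised with Dess–Martin periodinane to the single C4 ketone (2S,3S,3aS,5R)-5,7-dimethoxy-3-methyl-5-(prop-2-en-1-yl)-2-(3,4,5-trimethoxyphenyl)-3,3a-dihydro-1-benzofuran-4,6(2H,5H)-dione F10. Deprotonation at C3a (KHMDS, the only enolisable position) and trapping with PhNTf2 give the C4 enol triflate of the target skeleton F11. Reduction of the triflate with Pd(OAc)2 and PPh3 (zerovalent palladium formed in the flask), HCO2H and Bu3N replaces it by hydrogen and returns to the route at 25.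

## Further compounds

F1 | step 10 | (4S,5S)-4-methyl-5-(3,4,5-trimethoxyphenyl)oxolan-2-one | O=C1C[C@H](C)[C@@H](c2cc(OC)c(OC)c(OC)c2)O1
F2 | step 8 | tert-butyl {[(2S,3S)-3-(methoxymethyl)-2-(prop-2-en-1-yl)oxiran-2-yl]methyl} carbonate | C=CC[C@@]1(COC(=O)OC(C)(C)C)O[C@H]1COC
F3 | step 8 | (4R)-4-[(1S)-1-hydroxy-2-methoxyethyl]-4-(prop-2-en-1-yl)-1,3-dioxolan-2-one | C=CC[C@]1([C@@H](O)COC)COC(=O)O1
F4 | step 8 | (2R,3S)-4-methoxy-2-(prop-2-en-1-yl)butane-1,2,3-triol | C=CC[C@@]([C@@H](O)COC)(O)CO
F5 | step 8 | (4S,5R)-4-(methoxymethyl)-2-phenyl-5-(prop-2-en-1-yl)-1,3-dioxan-5-ol | C=CC[C@@]1(O)COC(c2ccccc2)O[C@H]1COC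
F6 | step 8 | (4S,5R)-5-methoxy-4-(methoxymethyl)-2-phenyl-5-(prop-2-en-1-yl)-1,3-dioxane | C=CC[C@@]1(OC)COC(c2ccccc2)O[C@H]1COC
F7 | step 12 | (2R,3S,4S)-4-hydroxy-N-methoxy-2-[(2R)-2-methoxy-2-(methoxyacetyl)-1-(triethylsilyloxy)pent-4-en-1-yl]-N,3-dimethyl-4-(3,4,5-trimethoxyphenyl)butanamide | C=CC[C@@](C(=O)COC)(OC)C(O[Si](CC)(CC)CC)[C@@H]([C@H](C)[C@H](O)c1cc(OC)c(OC)c(OC)c1)C(=O)N(C)OC
F8 | step 12 | bis(triethylsilyl) ether of F7 (C2 and C4 oxygens silylated) | C=CC[C@@](C(=O)COC)(OC)C(O[Si](CC)(CC)CC)[C@@H]([C@H](C)[C@H](O[Si](CC)(CC)CC)c1cc(OC)c(OC)c(OC)c1)C(=O)N(C)OC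
F9 | step 12 | (4R,6R)-2,4-dimethoxy-4-(prop-2-en-1-yl)-5-(triethylsilyloxy)-6-[(1S,2S)-1-(triethylsilyloxy)-1-(3,4,5-trimethoxyphenyl)propan-2-yl]cyclohexane-1,3-dione | C=CC[C@@]1(OC)C(O[Si](CC)(CC)CC)[C@@H]([C@H](C)[C@H](O[Si](CC)(CC)CC)c2cc(OC)c(OC)c(OC)c2)C(=O)C(OC)C1=O
F10 | step 14 | (2S,3S,3aS,5R)-5,7-dimethoxy-3-methyl-5-(prop-2-en-1-yl)-2-(3,4,5-trimethoxyphenyl)-3,3a-dihydro-1-benzofuran-4,6(2H,5H)-dione | C=CC[C@@]1(OC)C(=O)[C@@H]2C(=C(OC)C1=O)O[C@H](c1cc(OC)c(OC)c(OC)c1)[C@H]2C
F11 | step 14 | (2S,3S,5R)-5,7-dimethoxy-3-methyl-6-oxo-5-(prop-2-en-1-yl)-2-(3,4,5-trimethoxyphenyl)-2,3,5,6-tetrahydro-1-benzofuran-4-yl trifluoromethanesulfonate | C=CC[C@@]1(OC)C(OS(=O)(=O)C(F)(F)F)=C2C(=C(OC)C1=O)O[C@H](c1cc(OC)c(OC)c(OC)c1)[C@H]2C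
A1 | alternative 1 | 3a,4-dihydro derivative of the target (C3a–H and C4H2; C2, C3 and C5 as in 25; C4 trans to the C3 methyl group) | C=CC[C@@]1(OC)C[C@@H]2C(=C(OC)C1=O)O[C@H](c1cc(OC)c(OC)c(OC)c1)[C@H]2C
A2 | alternative 1 | (7R)-5,7-dimethoxy-1-methyl-7-(prop-2-en-1-yl)-2-(3,4,5-trimethoxyphenyl)spiro[2.5]octane-4,6-dione (aryl and methyl cis on the cyclopropane; spiro centre and C5 of the spirane unassigned) | C=CC[C@@]1(OC)CC2(C(=O)C(OC)C1=O)[C@H](C)[C@@H]2c1cc(OC)c(OC)c(OC)c1
A3 | alternative 2 | trans-(2S)-3-(dimethoxymethyl)-7-methoxy-6-(methoxymethoxy)-2-(3,4,5-trimethoxyphenyl)-2,3-dihydro-1-benzofuran | COCOc1ccc2c(c1OC)O[C@H](c1cc(OC)c(OC)c(OC)c1)[C@H]2C(OC)OC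
A4 | alternative 2 | (2S)-8-methoxy-7-(methoxymethoxy)-2-(3,4,5-trimethoxyphenyl)-2H-chromene | COCOc1ccc2C=C[C@@H](c3cc(OC)c(OC)c(OC)c3)Oc2c1OC
A5 | alternative 3 | 5-hydroxy-3a,4-dihydro intermediate (tertiary α-ketol; C2, C3 and C5 as in 25, hydroxyl in place of the C5 methoxy group) | C=CC[C@@]1(O)C[C@@H]2C(=C(OC)C1=O)O[C@H](c1cc(OC)c(OC)c(OC)c1)[C@H]2C
A6 | alternative 3 | (2Z)-methoxy[(3S,4S,5S)-4-methyl-3-(2-oxopent-4-en-1-yl)-5-(3,4,5-trimethoxyphenyl)oxolan-2-ylidene]acetaldehyde | C=CCC(=O)C[C@@H]1/C(=C(/OC)\C=O)O[C@H](c2cc(OC)c(OC)c(OC)c2)[C@H]1C
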